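**Plan**

1. Cuts: in the C20 acyl chain (C1 = ester carbonyl) the C9–C10 bond and then the C7–C8 bond, both read at the alkyne oxidation level (triple bonds at C5, C8, C11, C14); the ester C–O bond; in the diterpenol the CH2–CH2 bond next to the ring-bearing CH2 (sulfone alkylation) and the ring C1–CH2 bond ([3,3] shift).
2. Forward: enone → (R)-allylic alcohol → α-cyclogeranyl sulfone; alkylation with an 8-bromogeranyl benzyl ether and one reductive removal of sulfone and benzyl gives the C20 alcohol; esterification with hex-5-ynoic acid, C3 extension to a terminal 5,8-diyne, union with 1-bromoundeca-2,5-diyne, then one fourfold semi-hydrogenation.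
3. Enabling feature: C10 is the methylene between C8=C9 and C11=C12. With both alkenes written as alkynes, C9 is an acetylenic C–H and C10 a primary propargylic carbon, so a copper acetylide displacement joins the C29 ester (cyclohexene ring and both E-alkenes in place) to the C11 bromide.
4. Stereochemistry: ring C1 (S) comes from a CBS reduction whose carbinol centre is relayed across the cyclohexene face by a decarboxylative Claisen rearrangement; 2E,6E come from geraniol and an E-selective SeO2 oxidation; all four Z-alkenes come from syn hydrogenation of the tetrayne.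

Key step: step 14

Remark: the sense of the CBS reduction is taken from the usual model with the C2-alkenyl arm of the enone as the large group, so the (S)-oxazaborolidine is expected to give the (1R)-alcohol.

**Route**

Step 1
Reactants: 1 2,4,4-trimethylcyclohex-2-en-1-one
Product: 2 (1R)-2,4,4-trimethylcyclohex-2-en-1-ol
Conditions: (S)-2-methyl-CBS-oxazaborolidine (0.2 equiv), BH3·SMe2 (0.7 equiv), THF, −20 °C; then MeOH
Reagents that add atoms: none
Why: Corey–Bakshi–Shibata reduction, in which the catalyst-bound borane should deliver hydride to the carbonyl face left open when the alkenyl arm points away from the B-methyl group, giving 1,2-reduction to the (R)-carbinol.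

Step 2
Reactants: 2 (1R)-2,4,4-trimethylcyclohex-2-en-1-ol; 3 (p-tolylsulfonyl)acetic acid
Product: 4 (1R)-2,4,4-trimethylcyclohex-2-en-1-yl (p-tolylsulfonyl)acetate
Conditions: DCC, DMAP (cat.), CH2Cl2, 0 °C → rt
Reagents that add atoms: none
Why: Steglich esterification acylates the carbinol oxygen without touching the C–O stereocentre.

Step 3
Reactants: 4 (1R)-2,4,4-trimethylcyclohex-2-en-1-yl (p-tolylsulfonyl)acetate
Product: 7 p-tolyl [(1S)-2,6,6-trimethylcyclohex-2-en-1-yl]methyl sulfone, via silyl ketene acetal 5 (not isolated), via rearranged silyl ester 6 (not isolated)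
Conditions: N,O-bis(trimethylsilyl)acetamide (0.2 equiv), KOAc (0.1 equiv), toluene, 110 °C
Reagents that add atoms: none
Why: Decarboxylative Claisen rearrangement of an allylic sulfonylacetate, in which ketene acetal 5 should undergo an Ireland–Claisen [3,3] shift that forms the new C–C bond on the ring face that carried the C–O bond (suprafacial 1,3-transfer, (R)-carbinol to (S)-C1), after which acetate-induced desilylation of 6 and loss of CO2 leave the homoallylic sulfone.

Step 4
Reactants: 8 geraniol
Product: 10 benzyl geranyl ether, via sodium geranoxide 9 (not isolated)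
Conditions: NaH, DMF, 0 °C; then BnBr, 0 °C → rt
Reagents that add atoms: benzyl bromide, BrCc1ccccc1
Why: Williamson ether synthesis on a primary allylic alkoxide, which leaves the 2E alkene untouched.

Step 5
Reactants: 10 benzyl geranyl ether
Product: 11 (2E,6E)-8-(benzyloxy)-2,6-dimethylocta-2,6-dien-1-ol
Conditions: SeO2 (0.1 equiv), t-BuOOH (2 equiv), salicylic acid (0.1 equiv), CH2Cl2, rt
Reagents that add atoms: SeO2, O=[Se]=O (catalytic oxygen carrier); tert-butyl hydroperoxide, CC(C)(C)OO (terminal oxidant)
Why: SeO2-catalysed allylic (Riley-type) oxidation by ene reaction and [2,3] shift should attack the electron-richer terminal trisubstituted alkene and give the (E)-allylic alcohol, while the C2=C3 alkene is deactivated by the allylic ether oxygen.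

Step 6
Reactants: 11 (2E,6E)-8-(benzyloxy)-2,6-dimethylocta-2,6-dien-1-ol
Product: 12 benzyl (2E,6E)-8-bromo-3,7-dimethylocta-2,6-dien-1-yl ether
Conditions: CBr4, PPh3, CH2Cl2, 0 °C
Reagents that add atoms: carbon tetrabromide, BrC(Br)(Br)Br
Why: Appel reaction, an SN2 displacement at the primary allylic carbinol that should proceed without allylic transposition or loss of E geometry.

Step 7
Reactants: 7 p-tolyl [(1S)-2,6,6-trimethylcyclohex-2-en-1-yl]methyl sulfone; 12 benzyl (2E,6E)-8-bromo-3,7-dimethylocta-2,6-dien-1-yl ether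
Product: 14 benzyl (2E,6E)-3,7-dimethyl-9-(p-tolylsulfonyl)-9-[(1S)-2,6,6-trimethylcyclohex-2-en-1-yl]nona-2,6-dien-1-yl ether as both C9 epimers, via lithiated sulfone 13 (not isolated)
Conditions: n-BuLi, THF, −78 °C; then 12, DMPU, −78 → −20 °C
Reagents that add atoms: none
Why: Alkylation of an α-sulfonyl carbanion with a primary allylic bromide (sulfone-based terpene chain assembly, SN2 at CH2Br); the new sulfonyl-bearing centre forms as a mixture that step 8 erases, and the ring stereocentre is not touched.

Step 8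
Reactants: 14 benzyl (2E,6E)-3,7-dimethyl-9-(p-tolylsulfonyl)-9-[(1S)-2,6,6-trimethylcyclohex-2-en-1-yl]nona-2,6-dien-1-yl ether
Product: 15 (2E,6E)-3,7-dimethyl-9-[(1S)-2,6,6-trimethylcyclohex-2-en-1-yl]nona-2,6-dien-1-ol
Conditions: Li, EtNH2/THF, −78 °C; then NH4Cl
Reagents that add atoms: none
Why: Dissolving-metal (Benkeser-type) reduction should cleave the C–SO2Ar bond and the benzyl–O bond by electron transfer in one operation, as is usual at the end of sulfone-based polyprenol assembly, while isolated trisubstituted alkenes are not reduced at −78 °C.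

Step 9
Reactants: 15 (2E,6E)-3,7-dimethyl-9-[(1S)-2,6,6-trimethylcyclohex-2-en-1-yl]nona-2,6-dien-1-ol; 16 hex-5-ynoic acid
Product: 17 (2E,6E)-3,7-dimethyl-9-[(1S)-2,6,6-trimethylcyclohex-2-en-1-yl]nona-2,6-dien-1-yl hex-5-ynoate
Conditions: DCC, DMAP (cat.), CH2Cl2, 0 °C → rt
Reagents that add atoms: none
Why: Steglich esterification of a primary allylic alcohol under neutral conditions that do not ionise the allylic C–O bond.

Step 10
Reactants: 17 (2E,6E)-3,7-dimethyl-9-[(1S)-2,6,6-trimethylcyclohex-2-en-1-yl]nona-2,6-dien-1-yl hex-5-ynoate; 18 3-bromo-1-(trimethylsilyl)prop-1-yne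
Product: 20 (2E,6E)-3,7-dimethyl-9-[(1S)-2,6,6-trimethylcyclohex-2-en-1-yl]nona-2,6-dien-1-yl 9-(trimethylsilyl)nona-5,8-diynoate, via copper acetylide 19 (not isolated)
Conditions: CuI (1 equiv), K2CO3, Bu4NCl, DMF, rt, argon; then 18
Reagents that add atoms: none
Why: Copper-mediated coupling of a terminal alkyne with a propargylic bromide (SN2 by the monovalent copper acetylide) should form the C6–C7 bond, the silyl cap preventing further coupling of the new alkyne terminus.

Step 11
Reactants: 20 (2E,6E)-3,7-dimethyl-9-[(1S)-2,6,6-trimethylcyclohex-2-en-1-yl]nona-2,6-dien-1-yl 9-(trimethylsilyl)nona-5,8-diynoate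
Product: 21 (2E,6E)-3,7-dimethyl-9-[(1S)-2,6,6-trimethylcyclohex-2-en-1-yl]nona-2,6-dien-1-yl nona-5,8-diynoate
Conditions: Bu4NF, AcOH, THF, 0 °C
Reagents that add atoms: none
Why: Fluoride-induced protodesilylation of the alkynylsilane, buffered with AcOH so that the doubly propargylic C7 methylene does not isomerise to an allene and the ester is not cleaved.

Step 12
Reactants: 22 1-bromooct-2-yne; 23 prop-2-yn-1-ol
Product: 25 undeca-2,5-diyn-1-ol, via copper acetylide 24 (not isolated)
Conditions: 23, CuI (1 equiv), K2CO3, Bu4NCl, DMF, rt, argon; then 22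
Reagents that add atoms: none
Why: Copper-mediated alkyne–propargyl bromide coupling, in which the acetylide of propargyl alcohol should displace the primary bromide in an SN2 sense to give the skipped diyne.

Step 13
Reactants: 25 undeca-2,5-diyn-1-ol
Product: 26 1-bromoundeca-2,5-diyne
Conditions: CBr4, PPh3, CH2Cl2, −20 → 0 °C
Reagents that add atoms: carbon tetrabromide, BrC(Br)(Br)Br
Why: Appel reaction at a primary propargylic carbinol under neutral conditions, which should give the bromide without allene formation.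

Step 14
Reactants: 21 (2E,6E)-3,7-dimethyl-9-[(1S)-2,6,6-trimethylcyclohex-2-en-1-yl]nona-2,6-dien-1-yl nona-5,8-diynoate; 26 1-bromoundeca-2,5-diyne
Product: 28 (2E,6E)-3,7-dimethyl-9-[(1S)-2,6,6-trimethylcyclohex-2-en-1-yl]nona-2,6-dien-1-yl icosa-5,8,11,14-tetraynoate, via copper acetylide 27 (not isolated)
Conditions: CuI (1 equiv), K2CO3, Bu4NCl, DMF, rt, argon, dark; then 26
Reagents that add atoms: none
Why: Carbonate deprotonates the terminal C9–H of 21 in the presence of CuI to give the monovalent copper acetylide 27, which should displace bromide from the primary propargylic carbon C10 of 26 in an SN2 sense and so form the C9–C10 bond. The closest known reaction type is the copper-mediated coupling of terminal alkynes with propargylic halides, the standard entry to skipped polyynes. No ring is closed and no stereocentre is formed; the step completes the C20 chain with triple bonds at C5, C8, C11 and C14, so that the geometry of all four alkenes is left to one syn hydrogenation. The step needs SN2 over SN2' attack (no allene), no prototropic shift of the doubly propargylic methylenes C7, C10 and C13, no oxidative alkyne dimerisation and no attack on the allylic ester. These are secured by the unhindered primary bromide, by a base too weak to deprotonate propargylic C–H at room temperature, by exclusion of oxygen, and by the absence of any metal that ionises allylic esters.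

Step 15
Reactants: 28 (2E,6E)-3,7-dimethyl-9-[(1S)-2,6,6-trimethylcyclohex-2-en-1-yl]nona-2,6-dien-1-yl icosa-5,8,11,14-tetraynoate
Product: 29 (2E,6E)-3,7-dimethyl-9-[(1S)-2,6,6-trimethylcyclohex-2-en-1-yl]nona-2,6-dien-1-yl (5Z,8Z,11Z,14Z)-icosa-5,8,11,14-tetraenoate
Conditions: H2 (1 atm), Pd/CaCO3 poisoned with Pb(OAc)2, quinoline, EtOAc, 10 °C, stopped after 4 equiv H2
Reagents that add atoms: none
Why: Semi-hydrogenation on Pd/CaCO3–Pb(OAc)2 (Lindlar type) adds H2 syn to each of the four disubstituted alkynes to give Z-alkenes, while the three trisubstituted alkenes and the allylic ester should not be reduced under these conditions.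

**Compound list**

1 | 2,4,4-trimethylcyclohex-2-en-1-one | CC1=CC(C)(C)CCC1=O | starting material
2 | (1R)-2,4,4-trimethylcyclohex-2-en-1-ol | O[C@@H]1CCC(C)(C)C=C1C | intermediate
3 | (p-tolylsulfonyl)acetic acid | Cc1ccc(cc1)S(=O)(=O)CC(=O)O | starting material
4 | (1R)-2,4,4-trimethylcyclohex-2-en-1-yl (p-tolylsulfonyl)acetate | Cc1ccc(cc1)S(=O)(=O)CC(=O)O[C@@H]1CCC(C)(C)C=C1C | intermediate
5 | trimethylsilyl ketene acetal of 4 (not isolated; enol ether geometry not defined) | Cc1ccc(cc1)S(=O)(=O)C=C(O[Si](C)(C)C)O[C@@H]1CCC(C)(C)C=C1C | intermediate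
6 | trimethylsilyl 2-(p-tolylsulfonyl)-2-[(1S)-2,6,6-trimethylcyclohex-2-en-1-yl]acetate (not isolated; both epimers at the sulfonyl carbon) | Cc1ccc(cc1)S(=O)(=O)C(C(=O)O[Si](C)(C)C)[C@@H]1C(C)=CCCC1(C)C | intermediate
7 | p-tolyl [(1S)-2,6,6-trimethylcyclohex-2-en-1-yl]methyl sulfone | Cc1ccc(cc1)S(=O)(=O)C[C@@H]1C(C)=CCCC1(C)C | intermediate
8 | geraniol, (2E)-3,7-dimethylocta-2,6-dien-1-ol | CC(C)=CCC/C(C)=C/CO | starting material
9 | sodium geranoxide (not isolated) | CC(C)=CCC/C(C)=C/C[O-].[Na+] | intermediate
10 | benzyl geranyl ether | CC(C)=CCC/C(C)=C/COCc1ccccc1 | intermediate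
11 | (2E,6E)-8-(benzyloxy)-2,6-dimethylocta-2,6-dien-1-ol | OC/C(C)=C/CC/C(C)=C/COCc1ccccc1 | intermediate
12 | benzyl (2E,6E)-8-bromo-3,7-dimethylocta-2,6-dien-1-yl ether | BrC/C(C)=C/CC/C(C)=C/COCc1ccccc1 | intermediate
13 | α-lithio derivative of sulfone 7 (not isolated) | [Li]C(S(=O)(=O)c1ccc(C)cc1)[C@@H]1C(C)=CCCC1(C)C | intermediate
14 | benzyl (2E,6E)-3,7-dimethyl-9-(p-tolylsulfonyl)-9-[(1S)-2,6,6-trimethylcyclohex-2-en-1-yl]nona-2,6-dien-1-yl ether (both C9 epimers) | c1ccccc1COC/C=C(\C)CC/C=C(\C)CC(S(=O)(=O)c1ccc(C)cc1)[C@@H]1C(C)=CCCC1(C)C | intermediate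
15 | (2E,6E)-3,7-dimethyl-9-[(1S)-2,6,6-trimethylcyclohex-2-en-1-yl]nona-2,6-dien-1-ol | OC/C=C(\C)CC/C=C(\C)CC[C@@H]1C(C)=CCCC1(C)C | intermediate
16 | hex-5-ynoic acid | C#CCCCC(=O)O | starting material
17 | (2E,6E)-3,7-dimethyl-9-[(1S)-2,6,6-trimethylcyclohex-2-en-1-yl]nona-2,6-dien-1-yl hex-5-ynoate | C#CCCCC(=O)OC/C=C(\C)CC/C=C(\C)CC[C@@H]1C(C)=CCCC1(C)C | intermediate
18 | 3-bromo-1-(trimethylsilyl)prop-1-yne | C[Si](C)(C)C#CCBr | starting material
19 | copper acetylide of 17 (monovalent copper; not isolated) | [Cu]C#CCCCC(=O)OC/C=C(\C)CC/C=C(\C)CC[C@@H]1C(C)=CCCC1(C)C | intermediate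
20 | (2E,6E)-3,7-dimethyl-9-[(1S)-2,6,6-trimethylcyclohex-2-en-1-yl]nona-2,6-dien-1-yl 9-(trimethylsilyl)nona-5,8-diynoate | C[Si](C)(C)C#CCC#CCCCC(=O)OC/C=C(\C)CC/C=C(\C)CC[C@@H]1C(C)=CCCC1(C)C | intermediate
21 | (2E,6E)-3,7-dimethyl-9-[(1S)-2,6,6-trimethylcyclohex-2-en-1-yl]nona-2,6-dien-1-yl nona-5,8-diynoate | C#CCC#CCCCC(=O)OC/C=C(\C)CC/C=C(\C)CC[C@@H]1C(C)=CCCC1(C)C | intermediate
22 | 1-bromooct-2-yne | CCCCCC#CCBr | starting material
23 | prop-2-yn-1-ol | C#CCO | starting material
24 | copper acetylide of 23 (monovalent copper; not isolated) | [Cu]C#CCO | intermediate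
25 | undeca-2,5-diyn-1-ol | CCCCCC#CCC#CCO | intermediate
26 | 1-bromoundeca-2,5-diyne | CCCCCC#CCC#CCBr | intermediate
27 | copper acetylide of 21 (monovalent copper; not isolated) | [Cu]C#CCC#CCCCC(=O)OC/C=C(\C)CC/C=C(\C)CC[C@@H]1C(C)=CCCC1(C)C | intermediate
28 | (2E,6E)-3,7-dimethyl-9-[(1S)-2,6,6-trimethylcyclohex-2-en-1-yl]nona-2,6-dien-1-yl icosa-5,8,11,14-tetraynoate | CCCCCC#CCC#CCC#CCC#CCCCC(=O)OC/C=C(\C)CC/C=C(\C)CC[C@@H]1C(C)=CCCC1(C)C | intermediate
29 | (2E,6E)-3,7-dimethyl-9-[(1S)-2,6,6-trimethylcyclohex-2-en-1-yl]nona-2,6-dien-1-yl (5Z,8Z,11Z,14Z)-icosa-5,8,11,14-tetraenoate | CCCCC/C=C\C/C=C\C/C=C\C/C=C\CCCC(=O)OC/C=C(\C)CC/C=C(\C)CC[C@@H]1C(C)=CCCC1(C)C | target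

**Step count and risks**

Total step count: 15. Longest linear sequence: 10 steps (steps 1, 2, 3, 7, 8, 9, 10, 11, 14, 15; the branch through steps 4, 5, 6 is equally long).

Steps most likely to fail:

Step 3. The [3,3] shift must form a C–C bond at the ring carbon flanked by the gem-dimethyl group. If it is slow at 110 °C, thermal ionisation of the allylic sulfonylacetate may compete, with elimination to a cyclohexadiene or loss of optical purity by ion-pair return. The fallback sets out from 2 and comes back at 7, replacing the thermal [3,3] shift by an anionic [2,3] shift at low temperature. Deprotonation of 2 with KH in THF should give potassium (1R)-2,4,4-trimethylcyclohex-2-en-1-olate F1, which is alkylated with Bu3SnCH2I to tributyl({[(1R)-2,4,4-trimethylcyclohex-2-en-1-yl]oxy}methyl)stannane F2. Tin–lithium exchange with n-BuLi in THF at −78 °C gives the lithiomethyl ether F3, which should undergo a Wittig–Still [2,3] rearrangement on the oxygen-bearing ring face to [(1S)-2,6,6-trimethylcyclohex-2-en-1-yl]methanol F4. Di-p-tolyl disulfide and Bu3P should convert this alcohol into p-tolyl [(1S)-2,6,6-trimethylcyclohex-2-en-1-yl]methyl sulfide F5, and H2O2 with catalytic (NH4)6Mo7O24·4H2O in EtOH should oxidise sulfur only, returning 7.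

Step 15. Four triple bonds must be reduced in one pot. Alkenes formed early may stay on the catalyst and be over-reduced or isomerised before the last alkyne has reacted, or the reduction may stall and leave inseparable partly reduced material. The fallback sets out from 25 and comes back at 29, setting half of the Z-alkenes on a small fragment before the union. Hydrogenation of 25 over the nickel boride catalyst made from Ni(OAc)2·4H2O and NaBH4 with ethylenediamine in EtOH should give (2Z,5Z)-undeca-2,5-dien-1-ol F6, and CBr4/PPh3 should give (2Z,5Z)-1-bromoundeca-2,5-diene F7. Copper acetylide 27, made from 21 as in step 14, should displace the primary allylic bromide of F7 without a π-allyl intermediate and hence with retention of both Z-alkenes, giving (2E,6E)-3,7-dimethyl-9-[(1S)-2,6,6-trimethylcyclohex-2-en-1-yl]nona-2,6-dien-1-yl (11Z,14Z)-icosa-11,14-dien-5,8-diynoate F8. Semi-hydrogenation of only two triple bonds over Pd/CaCO3 poisoned with Pb(OAc)2 then gives 29.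

Step 1. Facial discrimination in hydride delivery may be incomplete because the alkenyl and methylene arms of the enone differ only moderately in size, and any shortfall in enantiomeric purity would be carried to the target. The fallback sets out from 1 and comes back at 2, replacing asymmetric reduction by enzymatic kinetic resolution. Luche reduction (NaBH4, CeCl3·7H2O, MeOH, 0 °C) should give racemic 2,4,4-trimethylcyclohex-2-en-1-ol F9. Burkholderia cepacia lipase with vinyl acetate in t-BuOMe, run to about half conversion, should acylate the (R)-enantiomer preferentially to (1R)-2,4,4-trimethylcyclohex-2-en-1-yl acetate F10, which is separated from the unreacted (S)-alcohol and methanolysed (K2CO3, MeOH) to 2.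

**Further compounds**

F1 | step 3 | potassium (1R)-2,4,4-trimethylcyclohex-2-en-1-olate | [K+].[O-][C@@H]1CCC(C)(C)C=C1C
F2 | step 3 | tributyl({[(1R)-2,4,4-trimethylcyclohex-2-en-1-yl]oxy}methyl)stannane | CCCC[Sn](CCCC)(CCCC)CO[C@@H]1CCC(C)(C)C=C1C
F3 | step 3 | {[(1R)-2,4,4-trimethylcyclohex-2-en-1-yl]oxy}methyllithium (not isolated) | [Li]CO[C@@H]1CCC(C)(C)C=C1C
F4 | step 3 | [(1S)-2,6,6-trimethylcyclohex-2-en-1-yl]methanol | OC[C@@H]1C(C)=CCCC1(C)C
F5 | step 3 | p-tolyl [(1S)-2,6,6-trimethylcyclohex-2-en-1-yl]methyl sulfide | Cc1ccc(cc1)SC[C@@H]1C(C)=CCCC1(C)C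
F6 | step 15 | (2Z,5Z)-undeca-2,5-dien-1-ol | CCCCC/C=C\C/C=C\CO
F7 | step 15 | (2Z,5Z)-1-bromoundeca-2,5-diene | CCCCC/C=C\C/C=C\CBr
F8 | step 15 | (2E,6E)-3,7-dimethyl-9-[(1S)-2,6,6-trimethylcyclohex-2-en-1-yl]nona-2,6-dien-1-yl (11Z,14Z)-icosa-11,14-dien-5,8-diynoate | CCCCC/C=C\C/C=C\CC#CCC#CCCCC(=O)OC/C=C(\C)CC/C=C(\C)CC[C@@H]1C(C)=CCCC1(C)C
F9 | step 1 | racemic 2,4,4-trimethylcyclohex-2-en-1-ol | OC1CCC(C)(C)C=C1C
F10 | step 1 | (1R)-2,4,4-trimethylcyclohex-2-en-1-yl acetate | CC(=O)O[C@@H]1CCC(C)(C)C=C1C
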